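Ring B (C1–C4, C4a, C8a; tetralone numbering, C1 ketone, C3 carbinol, C5 pyranone, C6 phenyl, C8 hydroxyl) is closed last by forming the aryl ketone bond C1–C8a: an intramolecular Friedel–Crafts acylation of the 4-aryl-3-silyloxybutanoic acid 7. It exploits the free C8 hydroxyl of ring A, which activates its ortho carbon C8a and ends up peri to the new ketone, and the tether from C4a, whose other ortho carbon C5 is blocked by the pyranone. Acid 7, with all five ring A substituents in place, arises in one operation from a Michael/aldol benzannulation of keto acid 4 (from an enantiopure 3-silyloxyglutarate half-ester, source of C3) with 4-phenylbut-3-yn-2-one.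

Key step: step 3

Remark: half-ester 2 is assumed to be purchased enantiopure (a statin side-chain building block); it is otherwise one step from commercial 3-[(tert-butyldimethylsilyl)oxy]glutaric anhydride by alkaloid-mediated methanolysis.

Step 1
Reactants: 1 4-methoxy-6-methyl-2H-pyran-2-one; 2 (3R)-3-[(tert-butyldimethylsilyl)oxy]-5-methoxy-5-oxopentanoic acid
Product: 4 (3S)-3-[(tert-butyldimethylsilyl)oxy]-6-(4-methoxy-2-oxo-2H-pyran-6-yl)-5-oxohexanoic acid, via lithiated pyranone 3 (not isolated)
Conditions: 1 (3.3 equiv), LiN(SiMe3)2 (3.2 equiv), THF, −78 °C; then 2 (1 equiv), −78 → −30 °C; cold 1 M HCl work-up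
Reagents that add atoms: none
Why: Claisen-type acylation in which the stabilized dienolate 3 attacks the methyl ester of the lithium carboxylate of 2 (the carboxylate is inert, and because only 3, not a stronger base, takes up the acidic protons the β-silyloxy group should not be eliminated), so the C3 stereocenter is carried over untouched and its descriptor changes from R to S only because the priorities of the two arms swap.

Step 2
Reactants: 4 (3S)-3-[(tert-butyldimethylsilyl)oxy]-6-(4-methoxy-2-oxo-2H-pyran-6-yl)-5-oxohexanoic acid; 5 4-phenylbut-3-yn-2-one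
Product: 7 (3S)-3-[(tert-butyldimethylsilyl)oxy]-4-[5-hydroxy-2-(4-methoxy-2-oxo-2H-pyran-6-yl)-[1,1'-biphenyl]-3-yl]butanoic acid, via enedione Michael adduct 6 (not isolated)
Conditions: Cs2CO3 (3 equiv), DMF, 23 → 60 °C; cold 1 M HCl work-up
Reagents that add atoms: none
Why: Base-mediated Michael/aldol-condensation benzannulation (a Robinson-type annulation with an ynone, so no oxidant is needed): the doubly activated methylene of 4 adds to the phenyl-bearing alkyne carbon of 5, the methyl ketone of adduct 6 closes onto the chain ketone (the future C4a), and loss of water with tautomerization should give the phenol of ring A; no stereocenter is formed and C3 is kept because the ketone of 4 sits as its stabilized enolate.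

Step 3
Reactants: 7 (3S)-3-[(tert-butyldimethylsilyl)oxy]-4-[5-hydroxy-2-(4-methoxy-2-oxo-2H-pyran-6-yl)-[1,1'-biphenyl]-3-yl]butanoic acid
Product: 9 (3S)-3-[(tert-butyldimethylsilyl)oxy]-8-hydroxy-5-(4-methoxy-2-oxo-2H-pyran-6-yl)-6-phenyl-3,4-dihydronaphthalen-1(2H)-one, via acid chloride 8 (not isolated)
Conditions: 1-chloro-N,N,2-trimethylprop-1-en-1-amine (1.1 equiv), CH2Cl2 (0.02 M), 0 °C; then SnCl4 (3 equiv), −78 → −30 °C; ice-water quench
Reagents that add atoms: none
Why: The chloroenamine should convert the acid into acid chloride 8 under neutral conditions (no HCl, so the silyl ether and the free phenol are left alone), and SnCl4 then ionises 8 to an acylium/tin complex that is attacked by C8a of ring A; loss of the C8a proton rearomatises the ring and the product is held as the tin chelate of the peri C8–O/C1=O pair until the quench. The closest known reaction type is the intramolecular Friedel–Crafts acylation that closes a 4-arylbutanoyl chloride to a 1-tetralone. Ring B closes in a 6-exo mode, the arene carbon C8a attacking the exocyclic acyl carbon C1 through a six-membered transition state. No stereocenter is formed, and C3 is not touched and keeps its S configuration. The step needs site selectivity on ring A and survival of the β-silyloxy group: only C8a and C5 can be reached through a six-membered ring, C5 carries the pyranone and has no proton to lose so attack there is reversible, C7 is out of reach, and C8a is the most electron-rich CH (ortho to the C8 hydroxyl and to the C4a arm, para to the phenyl-bearing C6). High dilution should suppress intermolecular O-acylation of the phenol, and the low temperature with the silyl ether in place should keep the β-oxygenated ketone from eliminating and aromatising ring B.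

Step 4
Reactants: 9 (3S)-3-[(tert-butyldimethylsilyl)oxy]-8-hydroxy-5-(4-methoxy-2-oxo-2H-pyran-6-yl)-6-phenyl-3,4-dihydronaphthalen-1(2H)-one
Product: 10 wailupemycin F, (3S)-3,8-dihydroxy-5-(4-hydroxy-2-oxo-2H-pyran-6-yl)-6-phenyl-3,4-dihydronaphthalen-1(2H)-one
Conditions: BBr3 (6 equiv), CH2Cl2, −78 → 0 °C; then MeOH, 0 °C
Reagents that add atoms: none
Why: Lewis-acid ether cleavage in which BBr3 complexes the pyranone carbonyl so that bromide removes the methyl group of the vinylogous ester by SN2, and the HBr/MeOH formed on quench removes the silyl ether, while the low temperature and the boron chelate of the peri-hydroxy ketone should keep the β-hydroxy ketone from dehydrating; no stereocenter is touched.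

Compound list
1 | 4-methoxy-6-methyl-2H-pyran-2-one | Cc1cc(OC)cc(=O)o1 | starting material
2 | (3R)-3-[(tert-butyldimethylsilyl)oxy]-5-methoxy-5-oxopentanoic acid | OC(=O)C[C@@H](O[Si](C)(C)C(C)(C)C)CC(=O)OC | starting material
3 | [(4-methoxy-2-oxo-2H-pyran-6-yl)methyl]lithium | [Li]Cc1cc(OC)cc(=O)o1 | intermediate
4 | (3S)-3-[(tert-butyldimethylsilyl)oxy]-6-(4-methoxy-2-oxo-2H-pyran-6-yl)-5-oxohexanoic acid | OC(=O)C[C@@H](O[Si](C)(C)C(C)(C)C)CC(=O)Cc1cc(OC)cc(=O)o1 | intermediate
5 | 4-phenylbut-3-yn-2-one | CC(=O)C#Cc1ccccc1 | starting material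
6 | (3S)-3-[(tert-butyldimethylsilyl)oxy]-6-(4-methoxy-2-oxo-2H-pyran-6-yl)-5,9-dioxo-7-phenyldec-7-enoic acid (C6 epimers, alkene isomers) | OC(=O)C[C@@H](O[Si](C)(C)C(C)(C)C)CC(=O)C(c1cc(OC)cc(=O)o1)C(=CC(C)=O)c1ccccc1 | intermediate
7 | (3S)-3-[(tert-butyldimethylsilyl)oxy]-4-[5-hydroxy-2-(4-methoxy-2-oxo-2H-pyran-6-yl)-[1,1'-biphenyl]-3-yl]butanoic acid | OC(=O)C[C@@H](O[Si](C)(C)C(C)(C)C)Cc1cc(O)cc(-c2ccccc2)c1-c1cc(OC)cc(=O)o1 | intermediate
8 | (3S)-3-[(tert-butyldimethylsilyl)oxy]-4-[5-hydroxy-2-(4-methoxy-2-oxo-2H-pyran-6-yl)-[1,1'-biphenyl]-3-yl]butanoyl chloride | ClC(=O)C[C@@H](O[Si](C)(C)C(C)(C)C)Cc1cc(O)cc(-c2ccccc2)c1-c1cc(OC)cc(=O)o1 | intermediate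
9 | (3S)-3-[(tert-butyldimethylsilyl)oxy]-8-hydroxy-5-(4-methoxy-2-oxo-2H-pyran-6-yl)-6-phenyl-3,4-dihydronaphthalen-1(2H)-one | O=C1C[C@@H](O[Si](C)(C)C(C)(C)C)Cc2c1c(O)cc(-c1ccccc1)c2-c1cc(OC)cc(=O)o1 | intermediate
10 | wailupemycin F, (3S)-3,8-dihydroxy-5-(4-hydroxy-2-oxo-2H-pyran-6-yl)-6-phenyl-3,4-dihydronaphthalen-1(2H)-one | O=C1C[C@@H](O)Cc2c1c(O)cc(-c1ccccc1)c2-c1cc(O)cc(=O)o1 | target

Total step count: 4. Longest linear sequence: 4 steps (2 → 4 → 7 → 9 → 10).

Steps most likely to fail

1. Step 2 (benzannulation). After the Michael addition the adduct may close through the wrong enolate (the chain methylene next to the ketone attacking the enone carbonyl), may lose silanolate by β-elimination, or may stall as the stabilized vinylogous anion or an O-cyclised pyran. The fallback sets out from 4 and comes back at 7. Keto acid 4 is taken through a Robinson annulation with commercial (E)-4-phenylbut-3-en-2-one (CC(=O)/C=C/c1ccccc1; Cs2CO3, DMF, 23 °C for the Michael addition, then pyrrolidine/AcOH, 50 °C for the aldol condensation), in which the methyl ketone of a saturated 1,5-diketone is the aldol donor. This should give (3S)-3-[(tert-butyldimethylsilyl)oxy]-4-[6-(4-methoxy-2-oxo-2H-pyran-6-yl)-3-oxo-5-phenylcyclohex-1-en-1-yl]butanoic acid F1 as a mixture of ring diastereomers. Dehydrogenative aromatisation of F1 with DDQ (1,4-dioxane, 80 °C) should then give 7.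

2. Step 3 (key ring closure). The Lewis acid may strip the silyl ether and trigger β-elimination with aromatisation of ring B, the acylium may be consumed by unproductive ipso attack at C5, or the phenol may be O-acylated intermolecularly. The fallback sets out from 7 and comes back at 9, closing the same bond at the aldehyde oxidation level without acid. BH3·SMe2 (THF, 0 °C) should reduce the acid to 6-[3-[(2S)-2-[(tert-butyldimethylsilyl)oxy]-4-hydroxybutyl]-5-hydroxy-[1,1'-biphenyl]-2-yl]-4-methoxy-2H-pyran-2-one F2. Parikh–Doering oxidation (SO3·pyridine, DMSO, i-Pr2NEt, 0 °C) should give (3S)-3-[(tert-butyldimethylsilyl)oxy]-4-[5-hydroxy-2-(4-methoxy-2-oxo-2H-pyran-6-yl)-[1,1'-biphenyl]-3-yl]butanal F3. EtMgBr (1.0 equiv, toluene/CH2Cl2, 0 → 23 °C) then forms the magnesium phenoxide, which should add the tethered aldehyde at its ortho carbon C8a through a chelate (ortho-specific hydroxyalkylation of a magnesium phenoxide), giving (3S)-3-[(tert-butyldimethylsilyl)oxy]-5-(4-methoxy-2-oxo-2H-pyran-6-yl)-6-phenyl-1,2,3,4-tetrahydronaphthalene-1,8-diol F4 as C1 epimers. MnO2 (CH2Cl2, 23 °C) should oxidise the benzylic alcohol of F4 to 9.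

3. Step 4 (global deprotection). The boron halide may promote β-elimination of the C3 oxygen with aromatisation of ring B, or cleavage of the vinylogous methyl ester may be incomplete at the low temperature the ketol tolerates. The fallback sets out from 9 and comes back at 10 in two mild stages. HF·pyridine (THF/pyridine, 0 → 23 °C) should remove the silyl ether to give (3S)-3,8-dihydroxy-5-(4-methoxy-2-oxo-2H-pyran-6-yl)-6-phenyl-3,4-dihydronaphthalen-1(2H)-one F5. LiI (EtOAc, reflux) should then dealkylate the vinylogous methyl ester by SN2 attack of iodide at the methyl group, with the pyranonate as a carboxylate-like leaving group, to give 10.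

Further compounds
F1 | step 2 | (3S)-3-[(tert-butyldimethylsilyl)oxy]-4-[6-(4-methoxy-2-oxo-2H-pyran-6-yl)-3-oxo-5-phenylcyclohex-1-en-1-yl]butanoic acid | OC(=O)C[C@@H](O[Si](C)(C)C(C)(C)C)CC1=CC(=O)CC(c2ccccc2)C1c1cc(OC)cc(=O)o1
F2 | step 3 | 6-[3-[(2S)-2-[(tert-butyldimethylsilyl)oxy]-4-hydroxybutyl]-5-hydroxy-[1,1'-biphenyl]-2-yl]-4-methoxy-2H-pyran-2-one | OCC[C@@H](O[Si](C)(C)C(C)(C)C)Cc1cc(O)cc(-c2ccccc2)c1-c1cc(OC)cc(=O)o1
F3 | step 3 | (3S)-3-[(tert-butyldimethylsilyl)oxy]-4-[5-hydroxy-2-(4-methoxy-2-oxo-2H-pyran-6-yl)-[1,1'-biphenyl]-3-yl]butanal | O=CC[C@@H](O[Si](C)(C)C(C)(C)C)Cc1cc(O)cc(-c2ccccc2)c1-c1cc(OC)cc(=O)o1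
F4 | step 3 | (3S)-3-[(tert-butyldimethylsilyl)oxy]-5-(4-methoxy-2-oxo-2H-pyran-6-yl)-6-phenyl-1,2,3,4-tetrahydronaphthalene-1,8-diol | OC1C[C@@H](O[Si](C)(C)C(C)(C)C)Cc2c1c(O)cc(-c1ccccc1)c2-c1cc(OC)cc(=O)o1
F5 | step 4 | (3S)-3,8-dihydroxy-5-(4-methoxy-2-oxo-2H-pyran-6-yl)-6-phenyl-3,4-dihydronaphthalen-1(2H)-one | O=C1C[C@@H](O)Cc2c1c(O)cc(-c1ccccc1)c2-c1cc(OC)cc(=O)o1
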